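## The problem

Compound 26 is an achiral hydroxylated pentabromodiphenyl ether. Ring A is a hydroquinone (OH at C1 and C4) with the ether oxygen at C2, bromine at C3 and C5, and its only hydrogen at C6. Ring B is bound through C1' and carries bromine at C2', C3' and C5', a hydroxyl at C4' and hydrogen at C6'. There is no stereocentre, so every difficulty is positional. The ether oxygen lies between C1–OH and C3–Br on ring A and beside C2'–Br on ring B. A late C–O coupling would therefore join a hindered, acidic phenol to a polybromoarene under copper or palladium conditions that C–Br bonds tolerate poorly. Ring B needs exactly one bromine meta to its hydroxyl besides the two that a phenol takes up ortho, and C6–H of ring A must survive that bromination. The bromohydroquinone of ring A is oxidised to a quinone by air in base or by bromine, and aryl bromides do not survive alkyllithiums or hydrogenolysis, so ring B bromine must enter after all organolithium steps and ring A must be unmasked last, under acid. The enabling feature is that C3(Br)–C4(O)–C5(Br)–C6(H) of ring A is the substituent sequence of C3 to C6 of a 3,5-dibromo-4-methoxy-2-pyrone, while C1 and C2 are two adjacent oxygen-bearing carbons, that is, an alkyne with an aryloxy group on one carbon and a hydroxyl surrogate on the other.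

## Retrosynthesis

**26 from 24.** The O–CH3 bond at C4 and the O–acetyl bond at C1 are cut last. Acetate 24 holds ring A as a methyl ether and an ester, so the oxidisable hydroquinone never meets bromine or base. One BBr3 treatment with a methanol quench should remove both groups (through monoacetate 25) under acidic, non-oxidising conditions. Two methyl ethers would be simpler to remove, but an acetate at C1 deactivates C6–H far better during the preceding bromination.

**24 from 22.** The three C–Br bonds of ring B are cut. Phenol 22 has free positions ortho to its hydroxyl at C3' and C5' and a trimethylsilyl group at C2'. Once C3' and C5' carry bromine (23), C2' and C6' are constitutionally equivalent, so the third bromine raises no question of position, only of number and rate. Direct C–H substitution meta to the hydroxyl of a 2,6-dibromophenol would need forcing conditions that neither stop cleanly at one bromine nor spare the p-aryloxyphenol. Silicon at C2' turns this into a fast ipso substitution that consumes exactly one equivalent. Silicon also survives the n-BuLi used earlier, which bromine would not.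

**22 from 19.** Three functional-group changes are unravelled: the O–Si bond of the ring B silyl ether (21 to 22), the acetate (20 to 21) and the C–O bond that replaces C–B (19 to 20). The order is fixed by reactivity. The boronate is oxidised before any electrophilic bromine is present, because an aryl boronate para to methoxy could suffer ipso-bromodeboronation. The new phenol is acetylated before ring B is unmasked, so that only ring B is an activated phenol during bromination.

**19 from 14 and 17.** This is the key cut: the C2–C3 and C1–C6 bonds of ring A, undoing a pyrone Diels–Alder reaction with loss of CO2. Cutting the diaryl ether C–O bond instead leads back to the hindered coupling described above. The cycloaddition forms no C–O bond at all and fixes all six substituents of ring A through the connectivity of the two partners. Alkyne 14 and pyrone 17 are each three or four steps from purchasable materials. The forward reaction must deliver one regiochemistry: boron carbon to pyrone C6, aryloxy carbon to pyrone C3.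

**17 from 15.** The two C–Br bonds of the pyrone are cut. C3 and C5 of 4-methoxy-2-pyrone 15 are its two nucleophilic positions (beta to the methoxy group and beta to the ring oxygen), so double electrophilic bromination through 16 should give 17 directly.

**14 from 9 and 10, and 9 from 6 and 7.** The C–B bond is cut to a lithium acetylide (12) and isopropoxy pinacol borate 10. The acetylide comes from dichlorovinyl ether 9 and n-BuLi through chloroalkyne 11. Ether 9 comes from phenol 6 and trichloroethylene 7 through dichloroacetylene 8. The ether C–O bond of the target is therefore made by adding an unhindered phenoxide to an sp carbon, the easiest possible setting, and ring A is then grown onto it. The n-BuLi step is the reason ring B is carried without bromine.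

**6 from 5, and 5 from 1.** The O–Si bond of the triisopropylsilyl ether and the C–Si bond are cut. In silylhydroquinone 5 the hydroxyl next to the trimethylsilyl group is shielded, so the bulky silyl chloride should take the remote one. The C–Si bond comes from bromohydroquinone 1 by O-silylation (2), bromine–lithium exchange (3) and 1,3-migration of silicon from oxygen to carbon (4). This places silicon exactly where the bromine was, ortho to the future ether oxygen.

## Roads not taken

**Alternative 1:** The cut is the C4–C5 bond of ring A, formed by electrocyclisation. Heating 4-methoxy-3-(2,3,5-tribromo-4-methoxyphenoxy)-4-vinylcyclobut-2-en-1-one A2 would open the four-membered ring to a dienylketene. Its 6π-electrocyclisation and tautomerisation would give 4-methoxy-3-(2,3,5-tribromo-4-methoxyphenoxy)phenol A1. Bromination ortho to the one free hydroxyl of A1 and BBr3 demethylation would finish the synthesis.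
- Merits: ring B arrives fully brominated as 2,3,5-tribromo-4-methoxyphenol A3, so no silicon marker and no protecting-group exchange is needed. The single free phenol of A1 directs the two ring A bromines to the right carbons. Only three steps follow ring formation, against five in the chosen plan.
- Weak points: in 3-(2,3,5-tribromo-4-methoxyphenoxy)cyclobut-3-ene-1,2-dione A4 and in A2 the ether oxygen sits on a vinylogous acyl carbon, and the phenoxide of A3 is a good leaving group. The vinylmetal addition that makes A2 from A4 therefore competes with addition–elimination that expels A3, and it must also spare three C–Br bonds. A3 is not a direct bromination product, because its methoxy group and not its hydroxyl is flanked by two bromines, and it needs four or five steps. A4, with one ring hydrogen, is several steps from squaric acid.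
- Comparison: overall length is about the same and the end game of this alternative is better. Against that, the chosen plan keeps the ether oxygen on a robust carbon throughout and runs all organometallic chemistry before ring B carries any C–Br bond.

**Alternative 2:** Ring B is not aromatic until late, and the ether C–O bond is made at an sp3 carbon. 3-Bromo-4-(2,4-dibromo-3,6-dimethoxyphenoxy)cyclohex-2-en-1-one A6 would be brominated at C2 and C6 and would lose HBr (three equivalents of bromine, one being spent on the dehydrogenation). This would give 2,3,6-tribromo-4-(2,4-dibromo-3,6-dimethoxyphenoxy)phenol A5, and BBr3 would then give the target.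
- Merits: 2,4-dibromo-3,6-dimethoxyphenol A7 should come in one step from 2,5-dimethoxyphenol A8, since bromine enters para and ortho to the hydroxyl. Here the alternative is better than the chosen plan, which spends a cycloaddition and a boron oxidation on a ring that ordinary bromination supplies. The bromine meta to the ring B hydroxyl is fixed by the enone carbon, so no marker is needed. The count, about seven steps, is the shortest but one.
- Weak points: A6 needs the aryloxy group at C4 and not at C6. That means gamma-functionalisation of a 3-bromocyclohexenone and substitution at a secondary allylic carbon by the hindered, weakly nucleophilic phenoxide of A7, with elimination and allylic transposition as competitors. The aromatising step offers three enolisable or brominatable ring positions (C2, C4, C6). It also exposes ring A, at that stage an alkyl aryl ether with one free position ortho to methoxy, to three equivalents of bromine and to HBr.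
- Comparison: this road is shorter and cheaper in ring A. The chosen plan sets against it that each of its selectivities rests on connectivity (cycloaddition polarity) or on a large rate difference (ipso substitution at silicon). Alternative 2 concentrates three unproven selectivities on its most advanced intermediates.

**Alternative 3:** The cut is the ether C–O bond and the adjacent C2'–Br bond together. CsF would release 3,5-dibromo-4-methoxybenzyne A11 from 2,4-dibromo-3-methoxy-6-(trimethylsilyl)phenyl triflate A10. The caesium salt of A7 would add at the aryne carbon remote from bromine, and CBr4 would brominate the resulting aryl anion. The product is 1,3-dibromo-2,5-dimethoxy-4-(2,3,5-tribromo-4-methoxyphenoxy)benzene A9, the permethylated target, and BBr3 would finish.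
- Merits: this is the most convergent plan. One step makes the hindered ether and places the fifth bromine, arynes accept hindered phenoxides, and the flanking bromine steers the addition.
- Weak points: the anion formed by the addition lies ortho to that same bromine. An ortho-bromoaryl anion loses bromide readily to give a new aryne, so bromine transfer from CBr4 must outrun the elimination with no proton source present; otherwise the substitution pattern scrambles. A10 is also hard to make, because the usual bromine–lithium exchange and silyl migration cannot distinguish its other C–Br bonds.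
- Comparison: if the three-component coupling worked, this road would be clearly superior in step count and convergence. The chosen plan accepts a longer linear sequence for a key step whose regiochemistry follows from ground-state polarity and whose product cannot decompose by the route that threatens the aryne adduct.

Key step: step 6

Remark: the target has no stereocentre; the only stereogenic species on the route, bridged lactone 18, is racemic and loses both centres in the step that forms it. 4-Methoxy-2H-pyran-2-one is taken to be purchasable.

## Route

Step 1
Reactants: 1 bromohydroquinone (2-bromobenzene-1,4-diol)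
Product: 5 2-(trimethylsilyl)benzene-1,4-diol, via 2-bromo-1,4-bis(trimethylsilyloxy)benzene 2 (not isolated), via [2,5-bis(trimethylsilyloxy)phenyl]lithium 3 (not isolated), via lithium 4-(trimethylsilyloxy)-2-(trimethylsilyl)phenoxide 4 (not isolated)
Conditions: (Me3Si)2NH, 80 °C, then evaporate; n-BuLi (1.1 equiv), THF, −78 °C to rt; aq. NH4Cl, rt
Reagents that add atoms: hexamethyldisilazane, C[Si](C)(C)N[Si](C)(C)C
Why: Exhaustive O-silylation gives 2; bromine–lithium exchange gives aryllithium 3, in which silicon migrates from the ortho oxygen to carbon (anionic 1,3-silyl shift, retro-Brook rearrangement) because a phenoxide is far more stable than an aryl anion; the remaining aryl O–SiMe3 bond of 4 is hydrolysed on aqueous work-up while the C–Si bond stays.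

Step 2
Reactants: 5 2-(trimethylsilyl)benzene-1,4-diol
Product: 6 4-(triisopropylsilyloxy)-2-(trimethylsilyl)phenol
Conditions: TIPSCl (1.05 equiv), imidazole, CH2Cl2, −20 to 0 °C, argon
Reagents that add atoms: chlorotriisopropylsilane, CC(C)[Si](Cl)(C(C)C)C(C)C
Why: Imidazole-mediated silylation of a phenol is governed by steric access; the C1 hydroxyl is flanked by the trimethylsilyl group and the C4 hydroxyl by two hydrogens, so the bulky silyl chloride should react at C4–OH only.

Step 3
Reactants: 6 4-(triisopropylsilyloxy)-2-(trimethylsilyl)phenol; 7 trichloroethylene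
Product: 9 (E)-1,2-dichlorovinyl 4-(triisopropylsilyloxy)-2-(trimethylsilyl)phenyl ether, via dichloroacetylene 8 (not isolated)
Conditions: K2CO3, DMF, 70 °C
Reagents that add atoms: none
Why: Base removes HCl from 7 to give dichloroacetylene 8 in the flask, and the phenoxide of 6 adds anti across it (the standard preparation of aryl 1,2-dichlorovinyl ethers from phenols); the ether C–O bond of the target is thus made at an sp carbon with no steric demand, and the silyl ether and the C–Si bond are spectators to anhydrous carbonate.

Step 4
Reactants: 9 (E)-1,2-dichlorovinyl 4-(triisopropylsilyloxy)-2-(trimethylsilyl)phenyl ether; 10 2-isopropoxy-4,4,5,5-tetramethyl-1,3,2-dioxaborolane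
Product: 14 2-[[4-(triisopropylsilyloxy)-2-(trimethylsilyl)phenoxy]ethynyl]-4,4,5,5-tetramethyl-1,3,2-dioxaborolane, via aryl chloroethynyl ether 11 (not isolated), via lithium aryloxyacetylide 12 (not isolated), via lithium alkynylborate 13 (not isolated)
Conditions: n-BuLi (2.2 equiv), THF, −78 to −40 °C; 10, −78 °C; HCl (1.0 equiv, 2 M in Et2O), −78 °C to rt; filter under argon, concentrate, use crude
Reagents that add atoms: none
Why: n-BuLi removes the vinylic proton, LiCl is lost to give chloroalkyne 11, and chlorine–lithium exchange gives acetylide 12 (the dichlorovinyl ether route to ynol ethers); 12 adds to boron of 10 to give borate 13, from which one equivalent of anhydrous HCl removes isopropoxide, as in the usual preparation of alkynyl pinacol boronates; the aryl C–Si and O–Si bonds do not react with n-BuLi at −78 °C, which a C–Br bond would.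

Step 5
Reactants: 15 4-methoxy-2H-pyran-2-one
Product: 17 3,5-dibromo-4-methoxy-2H-pyran-2-one, via 3-bromo-4-methoxy-2H-pyran-2-one 16 (not isolated)
Conditions: Br2 (2.3 equiv), NaOAc, AcOH, rt to 60 °C
Reagents that add atoms: bromine, BrBr
Why: Electrophilic substitution of a 2-pyrone occurs at C3 and C5; C3 (beta to the methoxy group, alpha to the carbonyl) should react first to give 16, and C5 (beta to the ring oxygen) second, with acetate taking up HBr.

Step 6
Reactants: 14 2-[[4-(triisopropylsilyloxy)-2-(trimethylsilyl)phenoxy]ethynyl]-4,4,5,5-tetramethyl-1,3,2-dioxaborolane; 17 3,5-dibromo-4-methoxy-2H-pyran-2-one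
Product: 19 2-[3,5-dibromo-4-methoxy-2-[4-(triisopropylsilyloxy)-2-(trimethylsilyl)phenoxy]phenyl]-4,4,5,5-tetramethyl-1,3,2-dioxaborolane, via bridged bicyclic lactone 18 (not isolated)
Conditions: 14 (1.0 equiv), 17 (1.5 equiv), o-xylene, 140 °C, sealed tube, argon
Reagents that add atoms: none
Why: The diene C3=C4–C5=C6 of pyrone 17 and the alkyne of 14 combine in a thermal, asynchronous [4+2] cycloaddition of inverse electron demand to bridged lactone 18, which loses CO2 by retro-[4+2] cycloreversion at the same temperature and gives the benzene ring of 19 directly. The closest known reaction type is the Diels–Alder/retro-Diels–Alder reaction of 2-pyrones with alkynyl pinacol boronates to arylboronates, together with the cycloadditions of 3,5-dibromo-2-pyrone with electron-rich dienophiles. Ring A closes as a six-membered carbocycle by intermolecular [4+2] cycloaddition, which forms the bonds from pyrone C3 to the aryloxy carbon and from pyrone C6 to the boron-bearing carbon; the cycloreversion then makes it aromatic. No stereocentre results: the two bridgehead centres of racemic 18 are fixed relative to each other by the bicycle and both vanish with CO2. The selectivity required is regiochemical and is secured by polarity: the oxygen lone pair makes the boron-bearing carbon the nucleophilic end of the ynol ether (the empty orbital on boron stabilises charge there as well), and this end bonds to C6, the electrophilic terminus of the pyrone conjugated with the lactone carbonyl, as enol ethers do with 3,5-dibromo-2-pyrone. The aryloxy carbon therefore ends next to C3–Br and the boron next to C6–H, which is the arrangement of C2 and C1 in ring A. An aryl ynol ether has no beta-hydrogen and cannot fragment to a ketene by retro-ene reaction, so it should tolerate the temperature; the two bromines should keep the diene electron-poor enough despite its 4-methoxy group.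

Step 7
Reactants: 19 2-[3,5-dibromo-4-methoxy-2-[4-(triisopropylsilyloxy)-2-(trimethylsilyl)phenoxy]phenyl]-4,4,5,5-tetramethyl-1,3,2-dioxaborolane
Product: 20 3,5-dibromo-4-methoxy-2-[4-(triisopropylsilyloxy)-2-(trimethylsilyl)phenoxy]phenol
Conditions: NaBO3·4H2O (3 equiv), THF/H2O 1:1, rt
Reagents that add atoms: sodium perborate (NaBO3·4H2O, written as its peroxoborate dimer), [Na+].[Na+].O[B-]1(O)OO[B-](O)(O)OO1
Why: Peroxide adds to boron and the aryl group migrates from boron to oxygen with retention of position (oxidation of an arylboronate to a phenol); perborate is mild enough to leave the aryl silyl ether and the C–Si bond alone.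

Step 8
Reactants: 20 3,5-dibromo-4-methoxy-2-[4-(triisopropylsilyloxy)-2-(trimethylsilyl)phenoxy]phenol
Product: 21 3,5-dibromo-4-methoxy-2-[4-(triisopropylsilyloxy)-2-(trimethylsilyl)phenoxy]phenyl acetate
Conditions: Ac2O, pyridine, DMAP (cat.), CH2Cl2, rt
Reagents that add atoms: acetic anhydride, CC(=O)OC(C)=O
Why: DMAP-catalysed O-acylation of a phenol; the acetate turns the strongly activating hydroxyl next to C6–H into a weak donor, which protects C6 of ring A in step 10.

Step 9
Reactants: 21 3,5-dibromo-4-methoxy-2-[4-(triisopropylsilyloxy)-2-(trimethylsilyl)phenoxy]phenyl acetate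
Product: 22 3,5-dibromo-2-[4-hydroxy-2-(trimethylsilyl)phenoxy]-4-methoxyphenyl acetate
Conditions: TBAF (1.1 equiv), AcOH (1.1 equiv), THF, 0 °C
Reagents that add atoms: none
Why: Fluoride cleaves the aryl O–Si bond (desilylation driven by the Si–F bond); buffering with acetic acid keeps the liberated phenoxide protonated so that it cannot take the acetyl group from ring A, and an unactivated aryl–SiMe3 bond does not react with buffered fluoride at 0 °C.

Step 10
Reactants: 22 3,5-dibromo-2-[4-hydroxy-2-(trimethylsilyl)phenoxy]-4-methoxyphenyl acetate
Product: 24 3,5-dibromo-4-methoxy-2-(2,3,5-tribromo-4-hydroxyphenoxy)phenyl acetate, via dibromo arylsilane 23 (not isolated)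
Conditions: NBS (3.1 equiv), MeCN, 0 °C to rt, dark
Reagents that add atoms: N-bromosuccinimide, O=C1CCC(=O)N1Br
Why: Electrophilic aromatic substitution first fills both positions ortho to the free phenol (C3' and C5'; para is blocked) to give 23; the third equivalent attacks C2' ipso, where the C–Si bond stabilises the cationic intermediate (ipso-bromodesilylation), so exactly one bromine should enter meta to the hydroxyl without acid; C6–H of ring A is deactivated by the acetate and two bromines.

Step 11
Reactants: 24 3,5-dibromo-4-methoxy-2-(2,3,5-tribromo-4-hydroxyphenoxy)phenyl acetate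
Product: 26 3,5-dibromo-2-(2,3,5-tribromo-4-hydroxyphenoxy)benzene-1,4-diol, via phenol monoacetate 25 (not isolated)
Conditions: BBr3 (4 equiv), CH2Cl2, −78 °C to rt; then MeOH, rt; argon, aq. Na2S2O4 wash
Reagents that add atoms: none
Why: BBr3 cleaves the aryl methyl ether (Lewis acid-assisted demethylation, MeBr leaves) and leaves the diaryl ether intact, giving 25 as its borate; the methanol quench generates HBr in methanol, which removes the aryl acetate by acid-catalysed transesterification, so the oxidisable bromohydroquinone appears only in the last step and only under acidic, non-oxidising conditions.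

## Compound list

1 | bromohydroquinone (2-bromobenzene-1,4-diol) | Oc1ccc(O)c(Br)c1 | starting material
2 | 2-bromo-1,4-bis(trimethylsilyloxy)benzene (formed in the flask) | C[Si](C)(C)Oc1ccc(O[Si](C)(C)C)c(Br)c1 | intermediate
3 | [2,5-bis(trimethylsilyloxy)phenyl]lithium (formed in the flask) | [Li]c1cc(O[Si](C)(C)C)ccc1O[Si](C)(C)C | intermediate
4 | lithium 4-(trimethylsilyloxy)-2-(trimethylsilyl)phenoxide (formed in the flask) | [Li+].[O-]c1ccc(O[Si](C)(C)C)cc1[Si](C)(C)C | intermediate
5 | 2-(trimethylsilyl)benzene-1,4-diol | Oc1ccc(O)c([Si](C)(C)C)c1 | intermediate
6 | 4-(triisopropylsilyloxy)-2-(trimethylsilyl)phenol | CC(C)[Si](Oc1ccc(O)c([Si](C)(C)C)c1)(C(C)C)C(C)C | intermediate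
7 | trichloroethylene | ClC=C(Cl)Cl | starting material
8 | dichloroacetylene (formed in the flask) | ClC#CCl | intermediate
9 | (E)-1,2-dichlorovinyl 4-(triisopropylsilyloxy)-2-(trimethylsilyl)phenyl ether | Cl/C=C(/Cl)Oc1ccc(O[Si](C(C)C)(C(C)C)C(C)C)cc1[Si](C)(C)C | intermediate
10 | 2-isopropoxy-4,4,5,5-tetramethyl-1,3,2-dioxaborolane | CC(C)OB1OC(C)(C)C(C)(C)O1 | starting material
11 | chloroethynyl 4-(triisopropylsilyloxy)-2-(trimethylsilyl)phenyl ether (formed in the flask) | ClC#COc1ccc(O[Si](C(C)C)(C(C)C)C(C)C)cc1[Si](C)(C)C | intermediate
12 | lithium [4-(triisopropylsilyloxy)-2-(trimethylsilyl)phenoxy]acetylide (formed in the flask) | [Li]C#COc1ccc(O[Si](C(C)C)(C(C)C)C(C)C)cc1[Si](C)(C)C | intermediate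
13 | lithium isopropoxy(pinacolato){[4-(triisopropylsilyloxy)-2-(trimethylsilyl)phenoxy]ethynyl}borate (formed in the flask) | [Li+].CC(C)O[B-]1(C#COc2ccc(O[Si](C(C)C)(C(C)C)C(C)C)cc2[Si](C)(C)C)OC(C)(C)C(C)(C)O1 | intermediate
14 | 2-[[4-(triisopropylsilyloxy)-2-(trimethylsilyl)phenoxy]ethynyl]-4,4,5,5-tetramethyl-1,3,2-dioxaborolane | CC(C)[Si](Oc1ccc(OC#CB2OC(C)(C)C(C)(C)O2)c([Si](C)(C)C)c1)(C(C)C)C(C)C | intermediate
15 | 4-methoxy-2H-pyran-2-one | COc1ccoc(=O)c1 | starting material
16 | 3-bromo-4-methoxy-2H-pyran-2-one (formed in the flask) | COc1ccoc(=O)c1Br | intermediate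
17 | 3,5-dibromo-4-methoxy-2H-pyran-2-one | O=c1occ(Br)c(OC)c1Br | intermediate
18 | 4,6-dibromo-5-methoxy-7-(4,4,5,5-tetramethyl-1,3,2-dioxaborolan-2-yl)-8-[4-(triisopropylsilyloxy)-2-(trimethylsilyl)phenoxy]-2-oxabicyclo[2.2.2]octa-5,7-dien-3-one (racemic, one enantiomer drawn; formed in the flask) | O=C1O[C@H]2C(Br)=C(OC)[C@]1(Br)C(Oc3ccc(O[Si](C(C)C)(C(C)C)C(C)C)cc3[Si](C)(C)C)=C2B4OC(C)(C)C(C)(C)O4 | intermediate
19 | 2-[3,5-dibromo-4-methoxy-2-[4-(triisopropylsilyloxy)-2-(trimethylsilyl)phenoxy]phenyl]-4,4,5,5-tetramethyl-1,3,2-dioxaborolane | COc1c(Br)cc(B2OC(C)(C)C(C)(C)O2)c(Oc2ccc(O[Si](C(C)C)(C(C)C)C(C)C)cc2[Si](C)(C)C)c1Br | intermediate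
20 | 3,5-dibromo-4-methoxy-2-[4-(triisopropylsilyloxy)-2-(trimethylsilyl)phenoxy]phenol | COc1c(Br)cc(O)c(Oc2ccc(O[Si](C(C)C)(C(C)C)C(C)C)cc2[Si](C)(C)C)c1Br | intermediate
21 | 3,5-dibromo-4-methoxy-2-[4-(triisopropylsilyloxy)-2-(trimethylsilyl)phenoxy]phenyl acetate | COc1c(Br)cc(OC(C)=O)c(Oc2ccc(O[Si](C(C)C)(C(C)C)C(C)C)cc2[Si](C)(C)C)c1Br | intermediate
22 | 3,5-dibromo-2-[4-hydroxy-2-(trimethylsilyl)phenoxy]-4-methoxyphenyl acetate | COc1c(Br)cc(OC(C)=O)c(Oc2ccc(O)cc2[Si](C)(C)C)c1Br | intermediate
23 | 3,5-dibromo-2-[3,5-dibromo-4-hydroxy-2-(trimethylsilyl)phenoxy]-4-methoxyphenyl acetate (formed in the flask) | COc1c(Br)cc(OC(C)=O)c(Oc2cc(Br)c(O)c(Br)c2[Si](C)(C)C)c1Br | intermediate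
24 | 3,5-dibromo-4-methoxy-2-(2,3,5-tribromo-4-hydroxyphenoxy)phenyl acetate | COc1c(Br)cc(OC(C)=O)c(Oc2cc(Br)c(O)c(Br)c2Br)c1Br | intermediate
25 | 3,5-dibromo-4-hydroxy-2-(2,3,5-tribromo-4-hydroxyphenoxy)phenyl acetate (formed in the flask) | CC(=O)Oc1cc(Br)c(O)c(Br)c1Oc1cc(Br)c(O)c(Br)c1Br | intermediate
26 | 3,5-dibromo-2-(2,3,5-tribromo-4-hydroxyphenoxy)benzene-1,4-diol | Oc1cc(Br)c(O)c(Br)c1Oc1cc(Br)c(O)c(Br)c1Br | target

## Step count and risks

Total steps: 11. Longest linear sequence: 10 steps (steps 1, 2, 3, 4, 6, 7, 8, 9, 10, 11 from bromohydroquinone 1); the pyrone branch is one step (step 5).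

**Step 6 (key step).** The most likely failure is thermal loss of the ynol ether boronate 14 (oligomerisation, or hydration by traces of water) before it is intercepted by a diene whose 4-methoxy group lowers its electrophilicity. Erosion of regioselectivity is less likely. The fallback gives up the cycloaddition for this ring and makes phenol 20 by nucleophilic aromatic substitution followed by a Dakin-type oxidation. It sets out from phenol 6. Purchased 2-fluoro-4-hydroxybenzaldehyde F1 would be brominated at both positions ortho to its hydroxyl (Br2, AcOH) to 3,5-dibromo-2-fluoro-4-hydroxybenzaldehyde F2 and methylated (MeI, K2CO3, acetone) to 3,5-dibromo-2-fluoro-4-methoxybenzaldehyde F3. The phenoxide of 6 would displace the fluoride, which is activated by the ortho formyl group (K2CO3, DMF, 80 °C), to give 3,5-dibromo-4-methoxy-2-[4-(triisopropylsilyloxy)-2-(trimethylsilyl)phenoxy]benzaldehyde F4. Baeyer–Villiger oxidation with 3-chloroperbenzoic acid would give 3,5-dibromo-4-methoxy-2-[4-(triisopropylsilyloxy)-2-(trimethylsilyl)phenoxy]phenyl formate F5, and methanolysis (NaHCO3, MeOH) would return to the route at 20.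

**Step 4.** The most likely failure is acid-induced hydration or HCl addition at the ynol ether, or protodeboronation, when borate 13 is broken up, with further loss on handling the crude boronate. The fallback changes the hydroxyl surrogate from boron to silicon. It sets out from 9. The acetylide 12 would be generated as before and quenched with chlorodimethylsilane to give {[4-(triisopropylsilyloxy)-2-(trimethylsilyl)phenoxy]ethynyl}dimethylsilane F6, which should survive neutral aqueous work-up and chromatography. Heating F6 with 17 should give, through the racemic 4,6-dibromo-7-(dimethylsilyl)-5-methoxy-8-[4-(triisopropylsilyloxy)-2-(trimethylsilyl)phenoxy]-2-oxabicyclo[2.2.2]octa-5,7-dien-3-one F7 and loss of CO2, [3,5-dibromo-4-methoxy-2-[4-(triisopropylsilyloxy)-2-(trimethylsilyl)phenoxy]phenyl]dimethylsilane F8, with the same polarity control as in step 6. Tamao–Fleming oxidation (H2O2, KF, KHCO3, THF/MeOH) would return to the route at 20. The trimethylsilyl group of ring B has no heteroatom or hydrogen on silicon and is inert to these conditions.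

**Step 10.** The most likely failure is protodesilylation at C2' by adventitious acid, or slow ipso substitution on the twice-brominated ring, leaving material one bromine short. Oxidation of the p-aryloxyphenol by excess reagent is a second risk. The fallback changes the order of events and sets out from 21. Ipso-bromodesilylation would be run first (Br2, NaHCO3, CH2Cl2, −78 to 0 °C), while ring B is still an electron-rich silyl ether, to give 2-[2-bromo-4-(triisopropylsilyloxy)phenoxy]-3,5-dibromo-4-methoxyphenyl acetate F9. Any bromine that enters ortho to the silyl ether instead is not lost, because that position is brominated later anyway. Buffered fluoride (TBAF, AcOH) would give 2-(2-bromo-4-hydroxyphenoxy)-3,5-dibromo-4-methoxyphenyl acetate F10, and NBS (2 equiv) would brominate both positions ortho to the phenol and return to the route at 24.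

**Step 5.** The most likely failure is incomplete substitution at C5, or addition of bromine across C5=C6 without re-formation of the pyrone, with lactone opening by acetate as a further loss. The fallback replaces direct substitution by addition–elimination in separate steps and sets out from 15. NBS (1 equiv, MeCN) would give 16, which would now be isolated. Br2 in CH2Cl2 would add across C5=C6 to give trans-3,5,6-tribromo-4-methoxy-5,6-dihydro-2H-pyran-2-one F11. Et3N would remove HBr (H5 is vinylogously acidic, and the bromine at C6 is an alpha-bromo ether) and return to the route at 17.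

**Step 2.** The most likely failure is air oxidation of the electron-rich silylhydroquinone 5 to its quinone during handling, or partial double silylation. The fallback reverses the order of the two silicon steps and sets out from 1. TIPSCl and imidazole would silylate the hydroxyl remote from bromine to give 2-bromo-4-(triisopropylsilyloxy)phenol F12, with the regioisomer removed by chromatography if the smaller bias of bromine lets some form. Hexamethyldisilazane would give [3-bromo-4-(trimethylsilyloxy)phenoxy]triisopropylsilane F13 (not isolated), and n-BuLi would induce the same bromine–lithium exchange and silyl migration and return to the route at 6 without passing through a free hydroquinone.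

## Further compounds

F1 | step 6 | 2-fluoro-4-hydroxybenzaldehyde (purchased starting material of the fallback) | O=Cc1ccc(O)cc1F
F2 | step 6 | 3,5-dibromo-2-fluoro-4-hydroxybenzaldehyde | O=Cc1cc(Br)c(O)c(Br)c1F
F3 | step 6 | 3,5-dibromo-2-fluoro-4-methoxybenzaldehyde | COc1c(Br)cc(C=O)c(F)c1Br
F4 | step 6 | 3,5-dibromo-4-methoxy-2-[4-(triisopropylsilyloxy)-2-(trimethylsilyl)phenoxy]benzaldehyde | COc1c(Br)cc(C=O)c(Oc2ccc(O[Si](C(C)C)(C(C)C)C(C)C)cc2[Si](C)(C)C)c1Br
F5 | step 6 | 3,5-dibromo-4-methoxy-2-[4-(triisopropylsilyloxy)-2-(trimethylsilyl)phenoxy]phenyl formate | COc1c(Br)cc(OC=O)c(Oc2ccc(O[Si](C(C)C)(C(C)C)C(C)C)cc2[Si](C)(C)C)c1Br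
F6 | step 4 | {[4-(triisopropylsilyloxy)-2-(trimethylsilyl)phenoxy]ethynyl}dimethylsilane | C[SiH](C)C#COc1ccc(O[Si](C(C)C)(C(C)C)C(C)C)cc1[Si](C)(C)C
F7 | step 4 | 4,6-dibromo-7-(dimethylsilyl)-5-methoxy-8-[4-(triisopropylsilyloxy)-2-(trimethylsilyl)phenoxy]-2-oxabicyclo[2.2.2]octa-5,7-dien-3-one (racemic, one enantiomer drawn) | O=C1O[C@H]2C(Br)=C(OC)[C@]1(Br)C(Oc3ccc(O[Si](C(C)C)(C(C)C)C(C)C)cc3[Si](C)(C)C)=C2[SiH](C)C
F8 | step 4 | [3,5-dibromo-4-methoxy-2-[4-(triisopropylsilyloxy)-2-(trimethylsilyl)phenoxy]phenyl]dimethylsilane | COc1c(Br)cc([SiH](C)C)c(Oc2ccc(O[Si](C(C)C)(C(C)C)C(C)C)cc2[Si](C)(C)C)c1Br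
F9 | step 10 | 2-[2-bromo-4-(triisopropylsilyloxy)phenoxy]-3,5-dibromo-4-methoxyphenyl acetate | COc1c(Br)cc(OC(C)=O)c(Oc2ccc(O[Si](C(C)C)(C(C)C)C(C)C)cc2Br)c1Br
F10 | step 10 | 2-(2-bromo-4-hydroxyphenoxy)-3,5-dibromo-4-methoxyphenyl acetate | COc1c(Br)cc(OC(C)=O)c(Oc2ccc(O)cc2Br)c1Br
F11 | step 5 | trans-3,5,6-tribromo-4-methoxy-5,6-dihydro-2H-pyran-2-one (racemic, one enantiomer drawn) | COC1=C(Br)C(=O)O[C@H](Br)[C@H]1Br
F12 | step 2 | 2-bromo-4-(triisopropylsilyloxy)phenol | CC(C)[Si](Oc1ccc(O)c(Br)c1)(C(C)C)C(C)C
F13 | step 2 | [3-bromo-4-(trimethylsilyloxy)phenoxy]triisopropylsilane | CC(C)[Si](Oc1ccc(O[Si](C)(C)C)c(Br)c1)(C(C)C)C(C)C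
A1 | alternative 1 | 4-methoxy-3-(2,3,5-tribromo-4-methoxyphenoxy)phenol | COc1ccc(O)cc1Oc1cc(Br)c(OC)c(Br)c1Br
A2 | alternative 1 | 4-methoxy-3-(2,3,5-tribromo-4-methoxyphenoxy)-4-vinylcyclobut-2-en-1-one (racemic) | C=CC1(OC)C(Oc2cc(Br)c(OC)c(Br)c2Br)=CC1=O
A3 | alternative 1 | 2,3,5-tribromo-4-methoxyphenol | COc1c(Br)cc(O)c(Br)c1Br
A4 | alternative 1 | 3-(2,3,5-tribromo-4-methoxyphenoxy)cyclobut-3-ene-1,2-dione | O=C1C=C(Oc2cc(Br)c(OC)c(Br)c2Br)C1=O
A5 | alternative 2 | 2,3,6-tribromo-4-(2,4-dibromo-3,6-dimethoxyphenoxy)phenol | COc1cc(Br)c(OC)c(Br)c1Oc1cc(Br)c(O)c(Br)c1Br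
A6 | alternative 2 | 3-bromo-4-(2,4-dibromo-3,6-dimethoxyphenoxy)cyclohex-2-en-1-one (racemic) | O=C1C=C(Br)C(Oc2c(OC)cc(Br)c(OC)c2Br)CC1
A7 | alternative 2 | 2,4-dibromo-3,6-dimethoxyphenol (also used in alternative 3) | COc1cc(Br)c(OC)c(Br)c1O
A8 | alternative 2 | 2,5-dimethoxyphenol | COc1ccc(OC)c(O)c1
A9 | alternative 3 | 1,3-dibromo-2,5-dimethoxy-4-(2,3,5-tribromo-4-methoxyphenoxy)benzene | COc1cc(Br)c(OC)c(Br)c1Oc1cc(Br)c(OC)c(Br)c1Br
A10 | alternative 3 | 2,4-dibromo-3-methoxy-6-(trimethylsilyl)phenyl trifluoromethanesulfonate | COc1c(Br)cc([Si](C)(C)C)c(OS(=O)(=O)C(F)(F)F)c1Br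
A11 | alternative 3 | 3,5-dibromo-4-methoxybenzyne | COC1=C(Br)C#CC=C1Br
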